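Ring B is disconnected at C9–C10 (labdane numbering). The C1 acetoxy oxygen is vicinal to quaternary C10, so a C1–C10 epoxide on a preformed ring A is a masked C10 radical: trivalent titanium opens it, the radical closes ring B 6-endo onto C9 of an E C8=C9 alkene, and loss of a C17 hydrogen leaves the C8=C17 methylidene while oxygen stays on C1. One operation therefore creates the trans-decalin, the C9 and C10 stereocentres and the exocyclic alkene. The precursor is an enantiopure ring A epoxy ester, made by auxiliary-controlled Diels–Alder reaction and iodolactonization, whose C5 chain carries the trisubstituted alkene and a but-2-ynyl end that later becomes the diene.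

Key step: step 9

Numbering: labdane numbering is used in the discussion (ring A = C1–C5 and C10; ring B = C5–C10; C17 = methylidene carbon on C8; C19 = ester carbon on C4; C20 = methyl on C10; side chain C11–C16 on C9). Systematic names use their own locants.

Remark on the chemistry: C4 of the cyclization precursor is a temporary stereocentre. It must be cis to the C5 chain only for the iodolactonization and is erased at the enolate stage (step 11), so epimerization at C4 after step 7 would not reach the target.

Step 1
Reactants: 1 geranyl bromide; 2 prop-1-ynylmagnesium bromide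
Product: 3 (5E)-6,10-dimethylundeca-5,9-dien-2-yne
Conditions: CuCl (10 mol %), THF, 0 °C to 50 °C
Reagents that add atoms: none
Why: Copper-catalysed SN2 alkynylation of a primary allylic bromide by an alkynyl Grignard reagent (the standard skipped-enyne synthesis) should bond the propynyl carbon to the CH2Br carbon and keep the E trisubstituted alkene.

Step 2
Reactants: 3 (5E)-6,10-dimethylundeca-5,9-dien-2-yne
Product: 5 (2E,6E)-2,6-dimethylundeca-2,6-dien-9-ynal, via allylic alcohol 4 (not isolated)
Conditions: SeO2 (cat.), t-BuOOH, salicylic acid (cat.), CH2Cl2, 0 °C to rt; aqueous work-up, then MnO2, CH2Cl2, rt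
Reagents that add atoms: tert-butyl hydroperoxide, CC(C)(C)OO (its oxygen is passed on by catalytic SeO2, O=[Se]=O)
Why: Catalytic SeO2 allylic oxidation (ene reaction then [2,3]-sigmatropic shift) should select the E methyl group of the more electron-rich, less hindered terminal isopropylidene, and MnO2 should then take the allylic alcohol to the E enal without touching the skipped enyne.

Step 3
Reactants: 5 (2E,6E)-2,6-dimethylundeca-2,6-dien-9-ynal
Product: 6 (3E,7E)-3,7-dimethyldodeca-1,3,7-trien-10-yne
Conditions: Ph3PCH3Br, n-BuLi, THF, 0 °C; then 5, −78 °C to rt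
Reagents that add atoms: methyltriphenylphosphonium bromide (as its ylide), C[P+](c1ccccc1)(c1ccccc1)c1ccccc1.[Br-]
Why: Wittig methylenation with the non-stabilised ylide should convert the aldehyde into the terminal alkene and leave both E trisubstituted alkenes and the skipped enyne in place at low temperature.

Step 4
Reactants: 7 (S)-4-benzyl-1,3-oxazolidin-2-one; 8 acryloyl chloride
Product: 10 (S)-3-acryloyl-4-benzyl-1,3-oxazolidin-2-one, via bromomagnesium salt 9 (not isolated)
Conditions: MeMgBr, THF, 0 °C; then 8, −78 °C to 0 °C
Reagents that add atoms: none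
Why: N-Acylation of the bromomagnesium salt of the oxazolidinone with the acid chloride is the established preparation of acryloyl imides and should avoid the polymerisation that lithium salts provoke, with the auxiliary stereocentre untouched.

Step 5
Reactants: 6 (3E,7E)-3,7-dimethyldodeca-1,3,7-trien-10-yne; 10 (S)-3-acryloyl-4-benzyl-1,3-oxazolidin-2-one
Product: 11 (4S)-4-benzyl-3-{(1R,2R)-3-methyl-2-[(3E)-3-methyloct-3-en-6-yn-1-yl]cyclohex-3-ene-1-carbonyl}-1,3-oxazolidin-2-one
Conditions: Et2AlCl (1.4 equiv), CH2Cl2, −78 °C to −40 °C
Reagents that add atoms: none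
Why: Oxazolidinone-auxiliary-controlled Diels–Alder reaction: the Et2AlCl-chelated s-cis imide should be attacked on the face opposite the benzyl group through the endo transition state, the unsubstituted diene terminus bonding to the β-carbon as the 1-alkyl substituent directs ("ortho" adduct), which sets C4 and C5 (both R) with the carbonyl group and the chain cis and places the methyl-bearing C1=C10 alkene in ring A.

Step 6
Reactants: 11 the Diels–Alder imide
Product: 13 (1R,2R)-3-methyl-2-[(3E)-3-methyloct-3-en-6-yn-1-yl]cyclohex-3-ene-1-carboxylic acid, via lithium peroxycarboxylate 12 (not isolated)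
Conditions: LiOH, H2O2, THF/H2O, 0 °C; then Na2SO3 (aq); then HCl to pH 2
Reagents that add atoms: hydrogen peroxide (acting as lithium hydroperoxide), OO
Why: Lithium hydroperoxide should cleave the exocyclic imide carbonyl selectively (standard auxiliary hydrolysis) at 0 °C without epimerising C4, and sulfite reduces the percarboxylate to the carboxylic acid while the auxiliary is recovered.

Step 7
Reactants: 13 the cyclohexene carboxylic acid
Product: 14 (1R,4R,5R,8R)-4-iodo-5-methyl-8-[(3E)-3-methyloct-3-en-6-yn-1-yl]-6-oxabicyclo[3.2.1]octan-7-one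
Conditions: I2, NaHCO3, MeCN/H2O, 0 °C, dark
Reagents that add atoms: iodine, II
Why: Iodolactonization: the carboxylate should add to the tertiary C10 of the ring alkene (five-membered lactone, Markovnikov) anti to the iodonium ion, which fixes the new C10–O bond on the face of the carboxyl group and the C5 chain and puts iodine on C1 on the other face, while the chain alkene and the alkyne have no internal nucleophile.

Step 8
Reactants: 14 the iodolactone
Product: 15 methyl (1R,2R,3R,6S)-1-methyl-2-[(3E)-3-methyloct-3-en-6-yn-1-yl]-7-oxabicyclo[4.1.0]heptane-3-carboxylate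
Conditions: K2CO3, MeOH, 0 °C to rt
Reagents that add atoms: methanol, CO
Why: Methoxide opens the lactone to the methyl ester and the freed C10 alkoxide displaces the anti C1 iodide with inversion (intramolecular Williamson epoxide closure), so the epoxide oxygen is cis to the C5 chain and the ester.

Step 9
Reactants: 15 the cis epoxy ester
Product: 17 methyl (1R,4S,4aR,5R,8aR)-5-(but-2-yn-1-yl)-4-hydroxy-4a-methyl-6-methylidenedecahydronaphthalene-1-carboxylate, via trimethylsilyl ether 16 (not isolated)
Conditions: Cp2TiCl2 (0.2 equiv), Mn dust (8 equiv), Me3SiCl (4 equiv), 2,4,6-collidine (7 equiv), degassed THF, rt, slow addition of 15; then 1 M HCl, THF, rt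
Reagents that add atoms: none
Why: Cp2TiCl, formed in the flask from Cp2TiCl2 and Mn, gives one electron to the epoxide and breaks the C10–O bond, leaving a titanium alkoxide on C1 and the tertiary C10 radical, which adds to C9; the tertiary C8 radical so formed meets a second Cp2TiCl and loses a C17 hydrogen to give the C8=C17 methylidene, and Me3SiCl with collidine recycles titanium and leaves C1–O as a silyl ether that the acid work-up cleaves. The closest known reaction type is the titanocene-mediated epoxide-opening radical cyclization of epoxypolyprenes that ends in exocyclic alkenes, here run as its second ring closure with the epoxide already on ring A. Ring B closes 6-endo-trig, because the methyl group on C8 hinders 5-exo attack and makes the 6-endo radical tertiary. C10 is set by the chair-like transition state in which the C5 tether and the C1 titanium alkoxide are equatorial on ring A, so C9 bonds to the face of C10 remote from the C1 oxygen (trans fusion, C10 methyl axial and cis to that oxygen), and C9 is set by the E geometry of the alkene, which places the butynyl arm equatorial. The step needs ring closure to outrun capture of the C10 radical by titanium and needs termination toward C17; the low stationary concentration of trivalent titanium under catalytic conditions with slow addition should secure the first, and the easier approach of the bulky titanium centre to the unhindered methyl hydrogens the second. C1 keeps the configuration fixed in step 8 because its C–O bond is never broken.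

Step 10
Reactants: 17 the C1 hydroxy ester
Product: 18 methyl (1R,4S,4aR,5R,8aR)-5-(but-2-yn-1-yl)-4a-methyl-6-methylidene-4-(triethylsilyloxy)decahydronaphthalene-1-carboxylate
Conditions: Et3SiOTf, 2,6-lutidine, CH2Cl2, −78 °C to 0 °C
Reagents that add atoms: triethylsilyl trifluoromethanesulfonate, CC[Si](CC)(CC)OS(=O)(=O)C(F)(F)F
Why: Silyl ether protection with a silyl triflate and 2,6-lutidine should silylate the hindered secondary C1 alcohol completely and removes the only acidic proton before the enolate and hydride steps.

Step 11
Reactants: 18 the triethylsilyl ether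
Product: 20 methyl (1R,4S,4aS,5R,8aS)-5-(but-2-yn-1-yl)-1,4a-dimethyl-6-methylidene-4-(triethylsilyloxy)decahydronaphthalene-1-carboxylate, via lithium enolate 19 (not isolated)
Conditions: LiN(i-Pr)2, THF, −78 °C to −40 °C; then MeI, −78 °C to 0 °C
Reagents that add atoms: iodomethane, CI
Why: Ester enolate alkylation: the axial C10 methyl group blocks the axial face of the C4 enolate, so methyl iodide should enter equatorially and leave the ester axial and cis to the C10 methyl, the known outcome for 4-carboxylate enolates of trans-decalins with an angular methyl group.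

Step 12
Reactants: 20 the C4-methylated ester
Product: 22 methyl (1R,4S,4aS,5R,8aS)-5-[(2E)-3-iodobut-2-en-1-yl]-1,4a-dimethyl-6-methylidene-4-(triethylsilyloxy)decahydronaphthalene-1-carboxylate, via alkenylzirconocene chloride 21 (not isolated)
Conditions: Cp2Zr(H)Cl (2.5 equiv), THF, rt to 40 °C; then I2, 0 °C
Reagents that add atoms: iodine, II
Why: Hydrozirconation of the methyl-substituted alkyne is a syn addition that, after equilibration with excess Cp2Zr(H)Cl, should place zirconium on the less hindered methyl-bearing C13, and iodinolysis with retention gives the E 2-iodoalkene, the alkyne reacting faster than the hindered 1,1-disubstituted alkene and the neopentyl ester.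

Step 13
Reactants: 22 the E alkenyl iodide
Product: 23 methyl (1R,4S,4aS,5R,8aS)-1,4a-dimethyl-6-methylidene-5-[(2E)-3-methylpenta-2,4-dien-1-yl]-4-(triethylsilyloxy)decahydronaphthalene-1-carboxylate
Conditions: tributyl(vinyl)stannane, Pd2(dba)3 (cat.), AsPh3, DMF, rt to 50 °C
Reagents that add atoms: tributyl(vinyl)stannane, C=C[Sn](CCCC)(CCCC)CCCC
Why: Stille cross-coupling of the alkenyl iodide with the vinylstannane under zerovalent palladium should proceed with retention of the alkene geometry and tolerates the ester, the silyl ether and the exocyclic alkene.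

Step 14
Reactants: 23 the silyl-protected triene
Product: 25 methyl (1R,4S,4aS,5R,8aS)-4-acetoxy-1,4a-dimethyl-6-methylidene-5-[(2E)-3-methylpenta-2,4-dien-1-yl]decahydronaphthalene-1-carboxylate (CNP0235031.1), via C1 alcohol 24 (not isolated)
Conditions: Bu4NF, THF, rt; then Et3N, DMAP (cat.), Ac2O, rt
Reagents that add atoms: acetic anhydride, CC(=O)OC(C)=O
Why: Fluoride cleaves the triethylsilyl ether and the liberated C1 alkoxide or alcohol is acetylated in the same flask by DMAP-catalysed acyl transfer, both operations being mild enough for the conjugated diene and leaving every stereocentre untouched.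

Compound list

1 | geranyl bromide, (2E)-1-bromo-3,7-dimethylocta-2,6-diene | CC(C)=CCC/C(C)=C/CBr | starting material
2 | prop-1-ynylmagnesium bromide | CC#C[Mg]Br | starting material
3 | (5E)-6,10-dimethylundeca-5,9-dien-2-yne | CC#CC/C=C(\C)CCC=C(C)C | intermediate
4 | (2E,6E)-2,6-dimethylundeca-2,6-dien-9-yn-1-ol (formed in the flask, not isolated) | CC#CC/C=C(\C)CC/C=C(\C)CO | intermediate
5 | (2E,6E)-2,6-dimethylundeca-2,6-dien-9-ynal | CC#CC/C=C(\C)CC/C=C(\C)C=O | intermediate
6 | (3E,7E)-3,7-dimethyldodeca-1,3,7-trien-10-yne | CC#CC/C=C(\C)CC/C=C(\C)C=C | intermediate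
7 | (S)-4-benzyl-1,3-oxazolidin-2-one | O=C1N[C@@H](Cc2ccccc2)CO1 | starting material
8 | acryloyl chloride | C=CC(Cl)=O | starting material
9 | bromomagnesium salt of 7, N–MgBr (formed in the flask, not isolated) | O=C1N([Mg]Br)[C@@H](Cc2ccccc2)CO1 | intermediate
10 | (S)-3-acryloyl-4-benzyl-1,3-oxazolidin-2-one | C=CC(=O)N1[C@@H](Cc2ccccc2)COC1=O | intermediate
11 | (4S)-4-benzyl-3-{(1R,2R)-3-methyl-2-[(3E)-3-methyloct-3-en-6-yn-1-yl]cyclohex-3-ene-1-carbonyl}-1,3-oxazolidin-2-one; carbonyl on C4 and chain on C5 cis | CC#CC/C=C(\C)CC[C@@H]1[C@H](C(=O)N2[C@@H](Cc3ccccc3)COC2=O)CCC=C1C | intermediate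
12 | lithium (1R,2R)-3-methyl-2-[(3E)-3-methyloct-3-en-6-yn-1-yl]cyclohex-3-ene-1-carboperoxoate (formed in the flask, not isolated) | CC#CC/C=C(\C)CC[C@@H]1[C@H](C(=O)O[O-])CCC=C1C.[Li+] | intermediate
13 | (1R,2R)-3-methyl-2-[(3E)-3-methyloct-3-en-6-yn-1-yl]cyclohex-3-ene-1-carboxylic acid | CC#CC/C=C(\C)CC[C@@H]1[C@H](C(=O)O)CCC=C1C | intermediate
14 | (1R,4R,5R,8R)-4-iodo-5-methyl-8-[(3E)-3-methyloct-3-en-6-yn-1-yl]-6-oxabicyclo[3.2.1]octan-7-one; lactone oxygen on C10 cis to the C5 chain, iodine on C1 anti to it | CC#CC/C=C(\C)CC[C@@H]1[C@H]2CC[C@@H](I)[C@]1(C)OC2=O | intermediate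
15 | methyl (1R,2R,3R,6S)-1-methyl-2-[(3E)-3-methyloct-3-en-6-yn-1-yl]-7-oxabicyclo[4.1.0]heptane-3-carboxylate; C1–C10 epoxide, C5 chain and C4 ester all cis | CC#CC/C=C(\C)CC[C@@H]1[C@H](C(=O)OC)CC[C@@H]2O[C@]12C | intermediate
16 | methyl (1R,4S,4aR,5R,8aR)-5-(but-2-yn-1-yl)-4a-methyl-6-methylidene-4-(trimethylsilyloxy)decahydronaphthalene-1-carboxylate (formed in the flask, not isolated) | CC#CC[C@@H]1C(=C)CC[C@H]2[C@@]1(C)[C@@H](O[Si](C)(C)C)CC[C@H]2C(=O)OC | intermediate
17 | methyl (1R,4S,4aR,5R,8aR)-5-(but-2-yn-1-yl)-4-hydroxy-4a-methyl-6-methylidenedecahydronaphthalene-1-carboxylate; trans-decalin, C10 methyl axial, C1–OH equatorial and cis to it, C4 ester axial and cis to it, butynyl arm on C9 equatorial | CC#CC[C@@H]1C(=C)CC[C@H]2[C@@]1(C)[C@@H](O)CC[C@H]2C(=O)OC | intermediate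
18 | methyl (1R,4S,4aR,5R,8aR)-5-(but-2-yn-1-yl)-4a-methyl-6-methylidene-4-(triethylsilyloxy)decahydronaphthalene-1-carboxylate | CC#CC[C@@H]1C(=C)CC[C@H]2[C@@]1(C)[C@@H](O[Si](CC)(CC)CC)CC[C@H]2C(=O)OC | intermediate
19 | lithium enolate of 18, C4=C19 ketene acetal (formed in the flask, not isolated) | CC#CC[C@@H]1C(=C)CC[C@H]2[C@@]1(C)[C@@H](O[Si](CC)(CC)CC)CCC2=C(OC)O[Li] | intermediate
20 | methyl (1R,4S,4aS,5R,8aS)-5-(but-2-yn-1-yl)-1,4a-dimethyl-6-methylidene-4-(triethylsilyloxy)decahydronaphthalene-1-carboxylate; C4 methyl equatorial, ester axial | CC#CC[C@@H]1C(=C)CC[C@H]2[C@@]1(C)[C@@H](O[Si](CC)(CC)CC)CC[C@@]2(C)C(=O)OC | intermediate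
21 | alkenylzirconocene chloride from 20, Cp2Zr(Cl) on C13 and hydrogen on C12 cis to it (formed in the flask, not isolated) | C/C(=C\C[C@@H]1C(=C)CC[C@H]2[C@@]1(C)[C@@H](O[Si](CC)(CC)CC)CC[C@@]2(C)C(=O)OC)[Zr](Cl)(C1C=CC=C1)C1C=CC=C1 | intermediate
22 | methyl (1R,4S,4aS,5R,8aS)-5-[(2E)-3-iodobut-2-en-1-yl]-1,4a-dimethyl-6-methylidene-4-(triethylsilyloxy)decahydronaphthalene-1-carboxylate | C/C(I)=C\C[C@@H]1C(=C)CC[C@H]2[C@@]1(C)[C@@H](O[Si](CC)(CC)CC)CC[C@@]2(C)C(=O)OC | intermediate
23 | methyl (1R,4S,4aS,5R,8aS)-1,4a-dimethyl-6-methylidene-5-[(2E)-3-methylpenta-2,4-dien-1-yl]-4-(triethylsilyloxy)decahydronaphthalene-1-carboxylate | C=C/C(C)=C/C[C@@H]1C(=C)CC[C@H]2[C@@]1(C)[C@@H](O[Si](CC)(CC)CC)CC[C@@]2(C)C(=O)OC | intermediate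
24 | methyl (1R,4S,4aS,5R,8aS)-4-hydroxy-1,4a-dimethyl-6-methylidene-5-[(2E)-3-methylpenta-2,4-dien-1-yl]decahydronaphthalene-1-carboxylate (formed in the flask, not isolated) | C=C/C(C)=C/C[C@@H]1C(=C)CC[C@H]2[C@@]1(C)[C@@H](O)CC[C@@]2(C)C(=O)OC | intermediate
25 | methyl (1R,4S,4aS,5R,8aS)-4-acetoxy-1,4a-dimethyl-6-methylidene-5-[(2E)-3-methylpenta-2,4-dien-1-yl]decahydronaphthalene-1-carboxylate, CNP0235031.1 | C=C/C(C)=C/C[C@@H]1C(=C)CC[C@H]2[C@@]1(C)[C@@H](OC(C)=O)CC[C@@]2(C)C(=O)OC | target

Total step count: 14. Longest linear sequence: 13 steps (steps 1–3 and 5–14); step 4 is a one-step side branch.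

Steps most likely to fail

Step 9. The C10 radical may be captured or reduced by titanium before it cyclizes, the ring may close in part to the cis-fused decalin, or termination may run toward endocyclic alkenes. The fallback sets out from 15 and closes ring B in the cationic manifold instead, with MeAlCl2 in CH2Cl2 at −78 °C (Lewis-acid epoxy-olefin cyclization). Ionization at tertiary C10 with backside attack by C9 enforces the same C9 and C10 configurations and the trans fusion, and the C8 cation loses a proton. The isomer with the C8=C17 methylidene is 17 itself, to be separated from endocyclic alkene isomers on AgNO3-impregnated silica, so the fallback comes back at 17 and makes no compound outside the list (F0).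

Step 12. Regiochemical equilibration of the alkenylzirconium may stay incomplete, and excess hydride may attack the C8=C17 alkene or the ester. The fallback sets out from 20 and adds boron and hydrogen syn across the alkyne by copper-catalysed borylcupration and protonation (CuCl, Xantphos, NaOt-Bu, B2pin2, MeOH, THF, rt), in which the boryl group should go to the less hindered methyl-bearing carbon. This should give methyl (1R,4S,4aS,5R,8aS)-1,4a-dimethyl-6-methylidene-5-[(2Z)-3-(4,4,5,5-tetramethyl-1,3,2-dioxaborolan-2-yl)but-2-en-1-yl]-4-(triethylsilyloxy)decahydronaphthalene-1-carboxylate F1. Suzuki–Miyaura coupling of this boronate with vinyl bromide (Pd(PPh3)4, aqueous K3PO4, THF, 50 °C) comes back at 23 and bypasses 21 and 22.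

Step 5. The two diene substituents direct the dienophile oppositely, so regioselectivity may erode, as may endo or facial selectivity, and the stoichiometric aluminium Lewis acid may degrade the polyunsaturated diene. The fallback sets out from 6 and uses a catalytic enantioselective Diels–Alder reaction with 2,2,2-trifluoroethyl acrylate under a chiral oxazaborolidinium catalyst. The catalyst is the o-tolyl oxazaborolidine from diphenylprolinol activated with Tf2NH, in the enantiomer that the established model assigns to the (1R,2R) adduct, in CH2Cl2 at −78 °C. This should give 2,2,2-trifluoroethyl (1R,2R)-3-methyl-2-[(3E)-3-methyloct-3-en-6-yn-1-yl]cyclohex-3-ene-1-carboxylate F2. Saponification (LiOH, THF/H2O, rt) comes back at acid 13, and steps 4 to 6 are then not needed.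

Further compounds

F0 | step 9 | none | none
F1 | step 12 | methyl (1R,4S,4aS,5R,8aS)-1,4a-dimethyl-6-methylidene-5-[(2Z)-3-(4,4,5,5-tetramethyl-1,3,2-dioxaborolan-2-yl)but-2-en-1-yl]-4-(triethylsilyloxy)decahydronaphthalene-1-carboxylate | C/C(=C\C[C@@H]1C(=C)CC[C@H]2[C@@]1(C)[C@@H](O[Si](CC)(CC)CC)CC[C@@]2(C)C(=O)OC)B1OC(C)(C)C(C)(C)O1
F2 | step 5 | 2,2,2-trifluoroethyl (1R,2R)-3-methyl-2-[(3E)-3-methyloct-3-en-6-yn-1-yl]cyclohex-3-ene-1-carboxylate | CC#CC/C=C(\C)CC[C@@H]1[C@H](C(=O)OCC(F)(F)F)CCC=C1C
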